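**Strategy.** Everything rests on closing ring C at the bond between the ketone carbon C4, already on ring A at C4a, and the methylene C3. The precursor is a ring A benzaldehyde whose O1 oxygen carries C2, C3 and ring B as a 1-arylvinyl ether. A chiral rhodium catalyst adds the aldehyde C–H across this alkene (intramolecular hydroacylation), forming C3–C4 and the (S) stereocentre at C2 in one isomerisation. The step exploits the C4 ketone, C3 methylene and hydrogen-bearing, O1-bound C2 of ring C. The C8 side chain comes from an Evans alkylation and a Negishi coupling; a second enol ether masks the C7 hydroxyl.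

Key step: step 14

Remark: flavanone numbering (O1, C2, C3, C4, C4a, C5–C8, C8a) is used for all ring A intermediates. Lavandulyl = 5-methyl-2-(prop-1-en-2-yl)hex-4-en-1-yl, TBS = tert-butyldimethylsilyl, MOM = methoxymethyl. The (R) side-chain centre of the target has the spatial arrangement of (S)-lavandulol, because CH2Ar ranks below isopropenyl whereas CH2OH, CH2I and the acyl carbon rank above it.

**Step 1**
Reactants: 1 (S)-4-benzyl-1,3-oxazolidin-2-one; 2 3-methylbut-2-enoyl chloride
Product: 4 (S)-4-benzyl-3-(3-methylbut-2-enoyl)-1,3-oxazolidin-2-one, via lithium oxazolidinide 3 (not isolated)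
Conditions: n-BuLi, THF, −78 °C; then 2, −78 → 0 °C
Reagents that add atoms: none
Why: N-acylation of the lithiated Evans auxiliary by the acid chloride at low temperature is fast and avoids ketene formation from the enoyl chloride.

**Step 2**
Reactants: 4; 5 1-bromo-3-methylbut-2-ene (prenyl bromide)
Product: 7 (S)-4-benzyl-3-[(2S)-5-methyl-2-(prop-1-en-2-yl)hex-4-enoyl]-1,3-oxazolidin-2-one, via sodium dienolate 6 (not isolated)
Conditions: NaN(SiMe3)2, THF, −78 °C; then 5, −78 → −40 °C; AcOH quench at −78 °C
Reagents that add atoms: none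
Why: Deconjugative Evans alkylation: γ-deprotonation gives the chelated (Z)-dienolate, which should be alkylated at the α-carbon on the face opposite the C4 benzyl group, setting the (2S) centre (the future (R) side-chain centre) under auxiliary control.

**Step 3**
Reactants: 7
Product: 8 (2S)-5-methyl-2-(prop-1-en-2-yl)hex-4-en-1-ol, (S)-lavandulol
Conditions: LiBH4, H2O (1 equiv), Et2O, 0 °C
Reagents that add atoms: none
Why: Reductive cleavage of the N-acyl oxazolidinone with LiBH4 should give the primary alcohol without touching the stereocentre or the alkenes, and the auxiliary is recovered.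

**Step 4**
Reactants: 8
Product: 9 (3S)-3-(iodomethyl)-2,6-dimethylhepta-1,5-diene, (S)-lavandulyl iodide
Conditions: PPh3, I2, imidazole, CH2Cl2, 0 °C → rt
Reagents that add atoms: iodine, [I][I]
Why: Appel-type iodination proceeds by SN2 displacement at the CH2 group, so the adjacent stereocentre is untouched.

**Step 5**
Reactants: 10 5-methoxybenzene-1,3-diol
Product: 11 1-methoxy-3,5-bis(methoxymethoxy)benzene
Conditions: MeOCH2Cl, i-Pr2NEt, CH2Cl2, 0 °C → rt
Reagents that add atoms: chloromethyl methyl ether, COCCl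
Why: O-alkylation of both phenols installs MOM ethers that protect the oxygens and direct the two ortho-metalations that follow.

**Step 6**
Reactants: 11
Product: 13 2-iodo-5-methoxy-1,3-bis(methoxymethoxy)benzene, via aryllithium 12 (not isolated)
Conditions: n-BuLi, THF, 0 °C; then I2, −78 °C → rt
Reagents that add atoms: iodine, [I][I]
Why: Directed ortho-metalation should occur at the position flanked by both coordinating MOM ethers (the future C8), and the aryllithium is trapped by iodine.

**Step 7**
Reactants: 9; 13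
Product: 15 5-methoxy-1,3-bis(methoxymethoxy)-2-[(2R)-lavandulyl]benzene, via alkylzinc iodide 14 (not isolated)
Conditions: 9 (1.3 equiv), Zn dust (activated with Me3SiCl and 1,2-dibromoethane), LiCl, THF, 40 °C; then 13, Pd(OAc)2 (3 mol %), 2-dicyclohexylphosphino-2',6'-dimethoxybiphenyl (6 mol %), THF, 50 °C
Reagents that add atoms: none
Why: Negishi coupling: the non-basic primary alkylzinc keeps its β-stereocentre, and a bulky biarylphosphine on palladium should make reductive elimination at the hindered aryl iodide faster than β-hydride elimination.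

**Step 8**
Reactants: 15
Product: 17 2-bromo-1-methoxy-3,5-bis(methoxymethoxy)-4-[(2R)-lavandulyl]benzene, via aryllithium 16 (not isolated)
Conditions: n-BuLi, TMEDA, THF, −20 → 0 °C; then BrCl2C–CCl2Br, −78 °C
Reagents that add atoms: 1,2-dibromo-1,1,2,2-tetrachloroethane, ClC(Cl)(Br)C(Cl)(Cl)Br
Why: A second directed ortho-metalation at one of the two equivalent ring positions between OMe and OMOM (the substrate is symmetric, so only one bromide can form) is trapped by a bromine donor that does not attack alkenes; this carbon becomes C4a.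

**Step 9**
Reactants: 17
Product: 18 4-bromo-5-methoxy-2-[(2R)-lavandulyl]benzene-1,3-diol
Conditions: HCl (1.25 M in MeOH), MeOH, 0 °C → rt
Reagents that add atoms: none
Why: Acid-catalysed transacetalisation to methanol should cleave the aryl MOM acetals much faster than the side-chain alkenes are protonated.

**Step 10**
Reactants: 19 4-hydroxybenzoic acid
Product: 21 4-[(tert-butyldimethylsilyl)oxy]benzoic acid, via silyl ester 20 (not isolated)
Conditions: t-BuMe2SiCl (2.2 equiv), imidazole, DMF, rt; then AcOH–THF–H2O (3:1:1), rt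
Reagents that add atoms: tert-butyldimethylsilyl chloride, CC(C)(C)[Si](C)(C)Cl
Why: Double silylation followed by selective hydrolysis of the labile silyl ester leaves the acid with its aryl silyl ether, which tolerates mild acid but not carbonate in methanol.

**Step 11**
Reactants: 21; 18
Product: 23 4-bromo-5-methoxy-2-[(2R)-lavandulyl]-1,3-phenylene bis[4-(TBS-oxy)benzoate], via acid chloride 22 (not isolated)
Conditions: 21 (2.4 equiv), (COCl)2, DMF (cat.), CH2Cl2, 0 °C → rt, evaporate; then 18, Et3N, DMAP, CH2Cl2, rt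
Reagents that add atoms: none
Why: DMAP-catalysed acylation with the acid chloride should esterify both phenols, including the hindered one between bromine and the side chain.

**Step 12**
Reactants: 23
Product: 24 2-bromo-1-methoxy-4-[(2R)-lavandulyl]-3,5-bis{1-[4-(TBS-oxy)phenyl]ethenyloxy}benzene
Conditions: Cp2TiMe2 (5 equiv), toluene–THF, 70 °C, dark; filtration through basic alumina
Reagents that add atoms: dimethyltitanocene, C[Ti](C)(C1C=CC=C1)C1C=CC=C1
Why: Petasis methylenation: Cp2Ti=CH2 formed thermally converts both aryl ester carbonyls into 1-arylvinyl ethers under non-acidic conditions that the aryl bromide, silyl ethers and alkenes tolerate; the new CH2 at O1 becomes C3.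

**Step 13**
Reactants: 24
Product: 26 6-methoxy-3-[(2R)-lavandulyl]-2,4-bis{1-[4-(TBS-oxy)phenyl]ethenyloxy}benzaldehyde, via aryllithium 25 (not isolated)
Conditions: n-BuLi (1.05 equiv), THF, −78 °C; then DMF, −78 → −20 °C; aq NH4Cl
Reagents that add atoms: N,N-dimethylformamide, CN(C)C=O
Why: Bromine–lithium exchange at −78 °C is faster than addition of n-BuLi to the styrenyl ethers, and formylation of the aryllithium with DMF puts the aldehyde carbon (C4) on C4a.

**Step 14**
Reactants: 26
Product: 27 (2S)-5-methoxy-8-[(2R)-lavandulyl]-2-[4-(TBS-oxy)phenyl]-7-{1-[4-(TBS-oxy)phenyl]ethenyloxy}chroman-4-one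
Conditions: [Rh(cod)Cl]2 (2.5 mol %), DTBM-SEGPHOS (5 mol %, one enantiomer), NaB[3,5-(CF3)2C6H3]4 (5 mol %), dry 1,4-dioxane, 60 °C
Reagents that add atoms: none
Why: Proposed new method: oxidative addition of the aldehyde C–H bond of 26 to cationic monovalent rhodium gives an acyl hydride of trivalent rhodium held by the flanking C5 methoxy and O1 oxygens, the 1,1-disubstituted enol-ether alkene inserts into Rh–H with hydride going to C2 and rhodium to the terminal carbon C3, and C–C reductive elimination from the seven-membered acyl(alkyl)rhodacycle forms the C3–C4 bond. The closest known reaction type is the rhodium/bisphosphine-catalysed enantioselective endo-hydroacylation of 1,1-disubstituted alkenes tethered to aromatic aldehydes (2-(2-arylallyl)benzaldehydes to 3-aryl-1-tetralones, N-(1-substituted vinyl)indole-2-carbaldehydes to the endo ketones), transposed here to an aryl 1-arylvinyl ether. Ring C is closed in a 6-endo-trig mode. The C2 stereocentre is set by catalyst control, the chiral bisphosphine selecting the alkene face that receives the hydride; the ligand enantiomer that gives the (2S)-flavanone is chosen by trial, the remote side-chain centre not being expected to intervene. The step needs 6-endo over 5-exo regioselectivity (the latter would place rhodium on the fully substituted C2 and lead to a 2-methyl-2-arylbenzofuran-3-one), which the 1,1-disubstitution of the alkene should secure, and acyl–alkyl coupling faster than decarbonylation, which oxygen chelation and the non-coordinating counter-ion should favour. Chemoselectivity is secured by geometry, since the second enol ether is para to the aldehyde and the side-chain alkenes cannot reach the metal through a small ring.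

**Step 15**
Reactants: 27
Product: 29 kushenol U, via mono-silyl flavanone 28 (not isolated)
Conditions: 0.2 M HCl, THF–H2O (4:1), 0 °C → rt; neutral work-up; then Bu4NF/AcOH (1:1), THF, 0 °C
Reagents that add atoms: none
Why: The electron-rich 1-arylvinyl aryl ether at C7 should be hydrolysed by dilute acid (C-protonation, hemiketal collapse) far faster than the side-chain alkenes react, and acetic acid-buffered fluoride then cleaves the aryl silyl ether without opening the flavanone, so C2 is not epimerised.

**Compound list**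
1 | (S)-4-benzyl-1,3-oxazolidin-2-one | O=C1N[C@@H](Cc2ccccc2)CO1 | starting material
2 | 3-methylbut-2-enoyl chloride | CC(C)=CC(=O)Cl | starting material
3 | lithium (S)-4-benzyl-2-oxo-1,3-oxazolidin-3-ide | [Li+].O=C1[N-][C@@H](Cc2ccccc2)CO1 | intermediate
4 | (S)-4-benzyl-3-(3-methylbut-2-enoyl)-1,3-oxazolidin-2-one | CC(C)=CC(=O)N1[C@@H](Cc2ccccc2)COC1=O | intermediate
5 | 1-bromo-3-methylbut-2-ene | CC(C)=CCBr | starting material
6 | sodium (Z)-dienolate of 4 | [Na+].C=C(C)/C=C(\[O-])N1[C@@H](Cc2ccccc2)COC1=O | intermediate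
7 | (S)-4-benzyl-3-[(2S)-5-methyl-2-(prop-1-en-2-yl)hex-4-enoyl]-1,3-oxazolidin-2-one | C=C(C)[C@H](CC=C(C)C)C(=O)N1[C@@H](Cc2ccccc2)COC1=O | intermediate
8 | (2S)-5-methyl-2-(prop-1-en-2-yl)hex-4-en-1-ol, (S)-lavandulol | C=C(C)[C@H](CC=C(C)C)CO | intermediate
9 | (3S)-3-(iodomethyl)-2,6-dimethylhepta-1,5-diene | C=C(C)[C@H](CC=C(C)C)CI | intermediate
10 | 5-methoxybenzene-1,3-diol | COc1cc(O)cc(O)c1 | starting material
11 | 1-methoxy-3,5-bis(methoxymethoxy)benzene | COCOc1cc(OC)cc(OCOC)c1 | intermediate
12 | [4-methoxy-2,6-bis(methoxymethoxy)phenyl]lithium | [Li]c1c(OCOC)cc(OC)cc1OCOC | intermediate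
13 | 2-iodo-5-methoxy-1,3-bis(methoxymethoxy)benzene | COCOc1cc(OC)cc(OCOC)c1I | intermediate
14 | [(2S)-5-methyl-2-(prop-1-en-2-yl)hex-4-en-1-yl]zinc iodide | C=C(C)[C@H](CC=C(C)C)C[Zn]I | intermediate
15 | 5-methoxy-1,3-bis(methoxymethoxy)-2-[(2R)-5-methyl-2-(prop-1-en-2-yl)hex-4-en-1-yl]benzene | C=C(C)[C@H](CC=C(C)C)Cc1c(OCOC)cc(OC)cc1OCOC | intermediate
16 | {6-methoxy-2,4-bis(methoxymethoxy)-3-[(2R)-lavandulyl]phenyl}lithium | C=C(C)[C@H](CC=C(C)C)Cc1c(OCOC)cc(OC)c([Li])c1OCOC | intermediate
17 | 2-bromo-1-methoxy-3,5-bis(methoxymethoxy)-4-[(2R)-lavandulyl]benzene | C=C(C)[C@H](CC=C(C)C)Cc1c(OCOC)cc(OC)c(Br)c1OCOC | intermediate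
18 | 4-bromo-5-methoxy-2-[(2R)-lavandulyl]benzene-1,3-diol | C=C(C)[C@H](CC=C(C)C)Cc1c(O)cc(OC)c(Br)c1O | intermediate
19 | 4-hydroxybenzoic acid | O=C(O)c1ccc(O)cc1 | starting material
20 | tert-butyldimethylsilyl 4-[(tert-butyldimethylsilyl)oxy]benzoate | CC(C)(C)[Si](C)(C)OC(=O)c1ccc(O[Si](C)(C)C(C)(C)C)cc1 | intermediate
21 | 4-[(tert-butyldimethylsilyl)oxy]benzoic acid | CC(C)(C)[Si](C)(C)Oc1ccc(C(=O)O)cc1 | intermediate
22 | 4-[(tert-butyldimethylsilyl)oxy]benzoyl chloride | CC(C)(C)[Si](C)(C)Oc1ccc(C(=O)Cl)cc1 | intermediate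
23 | 4-bromo-5-methoxy-2-[(2R)-lavandulyl]-1,3-phenylene bis[4-(TBS-oxy)benzoate] | C=C(C)[C@H](CC=C(C)C)Cc1c(OC(=O)c2ccc(O[Si](C)(C)C(C)(C)C)cc2)cc(OC)c(Br)c1OC(=O)c1ccc(O[Si](C)(C)C(C)(C)C)cc1 | intermediate
24 | 2-bromo-1-methoxy-4-[(2R)-lavandulyl]-3,5-bis{1-[4-(TBS-oxy)phenyl]ethenyloxy}benzene | C=C(C)[C@H](CC=C(C)C)Cc1c(OC(=C)c2ccc(O[Si](C)(C)C(C)(C)C)cc2)cc(OC)c(Br)c1OC(=C)c1ccc(O[Si](C)(C)C(C)(C)C)cc1 | intermediate
25 | aryllithium from 24 (Li in place of Br) | C=C(C)[C@H](CC=C(C)C)Cc1c(OC(=C)c2ccc(O[Si](C)(C)C(C)(C)C)cc2)cc(OC)c([Li])c1OC(=C)c1ccc(O[Si](C)(C)C(C)(C)C)cc1 | intermediate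
26 | 6-methoxy-3-[(2R)-lavandulyl]-2,4-bis{1-[4-(TBS-oxy)phenyl]ethenyloxy}benzaldehyde | C=C(C)[C@H](CC=C(C)C)Cc1c(OC(=C)c2ccc(O[Si](C)(C)C(C)(C)C)cc2)cc(OC)c(C=O)c1OC(=C)c1ccc(O[Si](C)(C)C(C)(C)C)cc1 | intermediate
27 | (2S)-5-methoxy-8-[(2R)-lavandulyl]-2-[4-(TBS-oxy)phenyl]-7-{1-[4-(TBS-oxy)phenyl]ethenyloxy}chroman-4-one | C=C(C)[C@H](CC=C(C)C)Cc1c(OC(=C)c2ccc(O[Si](C)(C)C(C)(C)C)cc2)cc(OC)c2c1O[C@H](c1ccc(O[Si](C)(C)C(C)(C)C)cc1)CC2=O | intermediate
28 | (2S)-7-hydroxy-5-methoxy-8-[(2R)-lavandulyl]-2-[4-(TBS-oxy)phenyl]chroman-4-one | C=C(C)[C@H](CC=C(C)C)Cc1c(O)cc(OC)c2c1O[C@H](c1ccc(O[Si](C)(C)C(C)(C)C)cc1)CC2=O | intermediate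
29 | kushenol U, (2S)-7-hydroxy-2-(4-hydroxyphenyl)-5-methoxy-8-[(2R)-lavandulyl]chroman-4-one | C=C(C)[C@H](CC=C(C)C)Cc1c(O)cc(OC)c2c1O[C@H](c1ccc(O)cc1)CC2=O | target

**Step count.** Total: 15 steps. Longest linear sequence: 12 steps (1, 2, 3, 4, 7, 8, 9, 11, 12, 13, 14, 15).

**Steps most likely to fail**

Step 14 (proposed new method). The acyl rhodium hydride may decarbonylate, the hydride may insert with the opposite regiochemistry (5-exo closure), or the alkene faces may be poorly discriminated. The fallback uses known reaction types, sets out from bromide 24 and keeps the same ring C closure at C3–C4. An intramolecular carbonylative Heck reaction (Pd(OAc)2, 1,3-bis(diphenylphosphino)propane, CO, Et3N, toluene, 100 °C) should proceed through oxidative addition to zerovalent palladium, CO insertion, 6-endo acylpalladation of the enol ether and β-hydride elimination. It should give the flavone 5-methoxy-8-[(2R)-lavandulyl]-2-[4-(TBS-oxy)phenyl]-7-{1-[4-(TBS-oxy)phenyl]ethenyloxy}-4H-chromen-4-one F1. Copper hydride-catalysed asymmetric conjugate reduction of this β,β-disubstituted enone (Cu(OAc)2, DTBM-SEGPHOS antipode chosen for (S), (EtO)2MeSiH, t-BuOH, toluene, 0 °C) then sets C2 and comes back to the route at 27.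

Step 7. Oxidative addition and transmetalation at the doubly ortho-substituted, electron-rich aryl iodide may be slow, so that β-hydride elimination or protodezincation consumes the alkyl partner. The fallback reverses the polarity and uses no palladium. It sets out from 11 and alcohol 8. The alcohol is converted (Tf2O, 2,6-lutidine, CH2Cl2, −78 °C, used at once) into (2S)-lavandulyl trifluoromethanesulfonate F2. This is added at −78 °C to aryllithium 12 generated from 11 as in step 6. SN2 alkylation by the highly reactive primary triflate should outrun elimination and comes back to the route at 15.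

Step 9. During acetal cleavage, protic acid may promote addition of a freed phenol across the neighbouring isopropenyl double bond (chroman formation). The fallback avoids both Brønsted acid and the free resorcinol and sets out from 17. Et3SiOTf with 2,2'-bipyridyl (CH2Cl2, 0 °C) should convert the aromatic MOM ethers directly into the silyl ethers, giving [4-bromo-5-methoxy-2-[(2R)-lavandulyl]-1,3-phenylene]bis(oxy)bis(triethylsilane) F3. Fluoride-catalysed silyl-to-acyl exchange with acid chloride 22 (CsF cat., MeCN, rt) then comes back to the route at 23.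

**Further compounds**
F1 | step 14 | 5-methoxy-8-[(2R)-lavandulyl]-2-[4-(TBS-oxy)phenyl]-7-{1-[4-(TBS-oxy)phenyl]ethenyloxy}-4H-chromen-4-one | C=C(C)[C@H](CC=C(C)C)Cc1c(OC(=C)c2ccc(O[Si](C)(C)C(C)(C)C)cc2)cc(OC)c2c1OC(c1ccc(O[Si](C)(C)C(C)(C)C)cc1)=CC2=O
F2 | step 7 | (2S)-5-methyl-2-(prop-1-en-2-yl)hex-4-en-1-yl trifluoromethanesulfonate | C=C(C)[C@H](CC=C(C)C)COS(=O)(=O)C(F)(F)F
F3 | step 9 | [4-bromo-5-methoxy-2-[(2R)-lavandulyl]-1,3-phenylene]bis(oxy)bis(triethylsilane) | C=C(C)[C@H](CC=C(C)C)Cc1c(O[Si](CC)(CC)CC)cc(OC)c(Br)c1O[Si](CC)(CC)CC
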